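The tetrahydrofuran ring (O1, C2–C5) is cut at O1–C5 and C2–C3. C5 with its aryl group and C4 with its CH2O arm come from a racemic trans-2-aryl-3-(silyloxymethyl)cyclopropane-1,1-dicarboxylate, O1 and C2 from pivaloyl-protected syringaldehyde. One tin-catalysed annulation closes the ring and fixes the cis relations C2/C5 and C4/C5 at once, exploiting the cis-2,5-diaryl ether and the cis C4/C5 pair of the meso target. The surplus ester at C3 is then removed through a lactone bridging C3 and C4, which forces the last cis relation. Pivalate phenols, benzyl esters and a silyl ether keep the whole end-game free of base.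

Key step: step 7

Assumption: the target is meso, so all chiral intermediates are made as racemates; each SMILES shows one enantiomer and only relative configuration is meant; ring atoms are numbered O1, C2 (aryl from the aldehyde), C3, C4, C5 (aryl from the cyclopropane).

Step 1
Reactants: 1 syringaldehyde (4-hydroxy-3,5-dimethoxybenzaldehyde)
Product: 2 4-formyl-2,6-dimethoxyphenyl pivalate
Conditions: PivCl (1.2 equiv), Et3N (1.5 equiv), DMAP (5 mol%), CH2Cl2, 0 °C to rt
Reagents that add atoms: pivaloyl chloride, CC(C)(C)C(=O)Cl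
Why: DMAP-catalysed O-acylation of the phenol with an acid chloride should proceed despite the two ortho methoxy groups, and the hindered aryl pivalate should then resist amines, borohydride and mild acid until the final hydride step; no stereocentre is formed.

Step 2
Reactants: 3 sinapaldehyde ((E)-3-(4-hydroxy-3,5-dimethoxyphenyl)prop-2-enal)
Product: 4 2,6-dimethoxy-4-[(E)-3-oxoprop-1-en-1-yl]phenyl pivalate
Conditions: PivCl (1.2 equiv), Et3N (1.5 equiv), DMAP (5 mol%), CH2Cl2, 0 °C to rt
Reagents that add atoms: pivaloyl chloride, CC(C)(C)C(=O)Cl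
Why: The same O-acylation leaves the enal untouched and turns the para oxygen into a weak donor, which is what the annulation in step 7 needs; the E alkene is carried through unchanged.

Step 3
Reactants: 5 dibenzyl malonate
Product: 6 dibenzyl 2-bromomalonate
Conditions: CBr4 (1.0 equiv), DBU (1.0 equiv), THF, −78 °C
Reagents that add atoms: carbon tetrabromide, BrC(Br)(Br)Br
Why: Electrophilic α-bromination of the malonate enolate by halogen transfer from CBr4 (the halogenation stage of a Bingel reaction) should stop at the monobromide when run cold with one equivalent of each reagent.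

Step 4
Reactants: 4 2,6-dimethoxy-4-[(E)-3-oxoprop-1-en-1-yl]phenyl pivalate; 6 dibenzyl 2-bromomalonate
Product: 7 dibenzyl trans-2-[3,5-dimethoxy-4-(pivaloyloxy)phenyl]-3-formylcyclopropane-1,1-dicarboxylate
Conditions: (±)-α,α-diphenylprolinol trimethylsilyl ether (20 mol%; either enantiomer serves), 2,6-lutidine (1.1 equiv), CH2Cl2, 0 °C to rt
Reagents that add atoms: none
Why: Michael-initiated ring closure under iminium–enamine catalysis, in which the bromomalonate adds to the β-carbon of the iminium ion of 4 and the resulting enamine displaces bromide (3-exo-tet); the two new stereocentres should come out trans because the ring closes through the rotamer that keeps the aryl group and the enamine carbon apart, which is also the more stable arrangement.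

Step 5
Reactants: 7 dibenzyl trans-2-[3,5-dimethoxy-4-(pivaloyloxy)phenyl]-3-formylcyclopropane-1,1-dicarboxylate
Product: 8 dibenzyl trans-2-[3,5-dimethoxy-4-(pivaloyloxy)phenyl]-3-(hydroxymethyl)cyclopropane-1,1-dicarboxylate
Conditions: NaBH4 (1.0 equiv), THF/MeOH (10:1), −20 °C, 15 min; AcOH quench; crude product taken on without chromatography
Reagents that add atoms: none
Why: Chemoselective borohydride reduction of the aldehyde in the presence of the malonate esters and the hindered aryl pivalate, with cold, short contact and an acidic quench meant to keep the new alcohol from closing onto the cis ester; no stereocentre changes.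

Step 6
Reactants: 8 dibenzyl trans-2-[3,5-dimethoxy-4-(pivaloyloxy)phenyl]-3-(hydroxymethyl)cyclopropane-1,1-dicarboxylate
Product: 9 dibenzyl trans-2-{[(tert-butyldimethylsilyl)oxy]methyl}-3-[3,5-dimethoxy-4-(pivaloyloxy)phenyl]cyclopropane-1,1-dicarboxylate
Conditions: TBSCl (1.3 equiv), imidazole (2.5 equiv), CH2Cl2, 0 °C to rt
Reagents that add atoms: tert-butyldimethylsilyl chloride, CC(C)(C)[Si](C)(C)Cl
Why: Imidazole-promoted silylation of a primary alcohol is fast and leaves the donor–acceptor cyclopropane closed; the silyl ether has no carbonyl oxygen that could open the activated ring from within and can later be removed without base.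

Step 7
Reactants: 9 dibenzyl trans-2-{[(tert-butyldimethylsilyl)oxy]methyl}-3-[3,5-dimethoxy-4-(pivaloyloxy)phenyl]cyclopropane-1,1-dicarboxylate; 2 4-formyl-2,6-dimethoxyphenyl pivalate
Product: 10 dibenzyl 2,4,5-cis-4-{[(tert-butyldimethylsilyl)oxy]methyl}-2,5-bis[3,5-dimethoxy-4-(pivaloyloxy)phenyl]tetrahydrofuran-3,3-dicarboxylate
Conditions: 2 (2.0 equiv), Sn(OTf)2 (10 mol%), 4 Å molecular sieves, CH2Cl2, rt
Reagents that add atoms: none
Why: Chelation of the geminal diester by divalent tin polarises the bond between the malonyl carbon and the aryl-bearing carbon of 9, the carbonyl oxygen of 2 attacks that benzylic carbon from the side opposite the departing malonyl carbon (SN2-like, inversion), and the tin malonate then adds to the oxocarbenium carbon; this is the known Lewis-acid formal [3+2] annulation of donor–acceptor cyclopropanes with aldehydes, a reaction type that extends to 2,3-disubstituted cyclopropanes. The tetrahydrofuran ring closes in the C2–C3 bond-forming event as a 5-(enolexo)-endo-trig aldol-type cyclisation. C5 is set by the inversion, which turns the trans aryl/CH2OSi relation of the cyclopropane into the cis C4/C5 relation, while C4 is carried through untouched. C2 is set in the ring closure through an envelope transition state in which the aryl group of the E oxocarbenium ion and the C5 aryl group are both pseudo-equatorial, hence 2,5-cis. The step needs clean inversion without ionisation to a free benzylic cation and cis-2,5 closure; the para pivaloyloxy group, a far weaker donor than an alkoxy group, should keep the opening SN2-like, and the ether-protected side chain offers no internal nucleophile.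

Step 8
Reactants: 10 dibenzyl 2,4,5-cis-4-{[(tert-butyldimethylsilyl)oxy]methyl}-2,5-bis[3,5-dimethoxy-4-(pivaloyloxy)phenyl]tetrahydrofuran-3,3-dicarboxylate
Product: 12 benzyl 4,6-bis[3,5-dimethoxy-4-(pivaloyloxy)phenyl]-1-oxotetrahydro-1H,3H-furo[3,4-c]furan-6a-carboxylate (cis-fused; both aryls cis to the lactone bridge), via hydroxymethyl diester 11 (not isolated)
Conditions: CSA (0.2 equiv), CH2Cl2/MeOH (4:1), 0 °C to 40 °C
Reagents that add atoms: none
Why: Acid-catalysed methanolysis of the primary silyl ether is followed by acid-catalysed lactonisation (intramolecular transesterification, 5-exo-trig) in which only the ester cis to the hydroxymethyl group can take part, since a trans-fused bicyclo[3.3.0] lactone is too strained, so the two diastereotopic esters are told apart and C3 becomes a stereocentre with its lactone carbonyl cis to C4.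

Step 9
Reactants: 12 benzyl 4,6-bis[3,5-dimethoxy-4-(pivaloyloxy)phenyl]-1-oxotetrahydro-1H,3H-furo[3,4-c]furan-6a-carboxylate
Product: 14 4,6-bis[3,5-dimethoxy-4-(pivaloyloxy)phenyl]tetrahydro-1H,3H-furo[3,4-c]furan-1-one (cis-fused; both aryls cis to the lactone bridge), via lactone acid 13 (not isolated)
Conditions: H2 (1 atm), 10% Pd/C, EtOAc, rt; filter, concentrate; toluene, 110 °C
Reagents that add atoms: none
Why: Hydrogenolysis of the benzyl ester gives a malonic-type acid that should lose CO2 on heating through the usual six-membered cyclic transition state (malonic acid decarboxylation), and the lactone enol so formed can only tautomerise to the cis-fused lactone, so the hydrogen at C3 arrives trans to its neighbours' substituents and the all-cis array is complete.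

Step 10
Reactants: 14 4,6-bis[3,5-dimethoxy-4-(pivaloyloxy)phenyl]tetrahydro-1H,3H-furo[3,4-c]furan-1-one
Product: 15 4,4′-[(2R,3R,4S,5S)-3,4-bis(hydroxymethyl)tetrahydrofuran-2,5-diyl]bis(2,6-dimethoxyphenol) (meso; all-cis; CNP0170897.3)
Conditions: LiAlH4 (5 equiv), THF, 0 °C to rt, lactone added to the hydride; EtOAc quench, aq. KNaC4H4O6 (potassium sodium tartrate), pH kept near 6
Reagents that add atoms: none
Why: LiAlH4 reduction of the lactone to the 1,4-diol and reductive cleavage of both aryl pivalates should occur in one operation, and the C3 configuration should hold because the intermediate aluminium lactolate is reduced in excess hydride faster than any open aldehyde could enolise.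

Compound list
1 | syringaldehyde (4-hydroxy-3,5-dimethoxybenzaldehyde) | COc1cc(C=O)cc(OC)c1O | starting material
2 | 4-formyl-2,6-dimethoxyphenyl pivalate | COc1cc(C=O)cc(OC)c1OC(=O)C(C)(C)C | intermediate
3 | sinapaldehyde, (E)-3-(4-hydroxy-3,5-dimethoxyphenyl)prop-2-enal | COc1cc(/C=C/C=O)cc(OC)c1O | starting material
4 | 2,6-dimethoxy-4-[(E)-3-oxoprop-1-en-1-yl]phenyl pivalate | COc1cc(/C=C/C=O)cc(OC)c1OC(=O)C(C)(C)C | intermediate
5 | dibenzyl malonate | O=C(CC(=O)OCc1ccccc1)OCc1ccccc1 | starting material
6 | dibenzyl 2-bromomalonate | O=C(OCc1ccccc1)C(Br)C(=O)OCc1ccccc1 | intermediate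
7 | dibenzyl trans-2-[3,5-dimethoxy-4-(pivaloyloxy)phenyl]-3-formylcyclopropane-1,1-dicarboxylate (racemic) | O=C(OCc1ccccc1)C2(C(=O)OCc1ccccc1)[C@H](C=O)[C@H]2c1cc(OC)c(OC(=O)C(C)(C)C)c(OC)c1 | intermediate
8 | dibenzyl trans-2-[3,5-dimethoxy-4-(pivaloyloxy)phenyl]-3-(hydroxymethyl)cyclopropane-1,1-dicarboxylate (racemic) | O=C(OCc1ccccc1)C2(C(=O)OCc1ccccc1)[C@H](CO)[C@H]2c1cc(OC)c(OC(=O)C(C)(C)C)c(OC)c1 | intermediate
9 | dibenzyl trans-2-{[(tert-butyldimethylsilyl)oxy]methyl}-3-[3,5-dimethoxy-4-(pivaloyloxy)phenyl]cyclopropane-1,1-dicarboxylate (racemic) | O=C(OCc1ccccc1)C2(C(=O)OCc1ccccc1)[C@H](CO[Si](C)(C)C(C)(C)C)[C@H]2c1cc(OC)c(OC(=O)C(C)(C)C)c(OC)c1 | intermediate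
10 | dibenzyl 2,4,5-cis-4-{[(tert-butyldimethylsilyl)oxy]methyl}-2,5-bis[3,5-dimethoxy-4-(pivaloyloxy)phenyl]tetrahydrofuran-3,3-dicarboxylate (racemic; both aryls and the CH2OSi group on one face) | COc1cc([C@H]2O[C@@H](c3cc(OC)c(OC(=O)C(C)(C)C)c(OC)c3)[C@@H](CO[Si](C)(C)C(C)(C)C)C2(C(=O)OCc3ccccc3)C(=O)OCc3ccccc3)cc(OC)c1OC(=O)C(C)(C)C | intermediate
11 | dibenzyl 2,4,5-cis-4-(hydroxymethyl)-2,5-bis[3,5-dimethoxy-4-(pivaloyloxy)phenyl]tetrahydrofuran-3,3-dicarboxylate (racemic; not isolated) | COc1cc([C@H]2O[C@@H](c3cc(OC)c(OC(=O)C(C)(C)C)c(OC)c3)[C@@H](CO)C2(C(=O)OCc3ccccc3)C(=O)OCc3ccccc3)cc(OC)c1OC(=O)C(C)(C)C | intermediate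
12 | benzyl 4,6-bis[3,5-dimethoxy-4-(pivaloyloxy)phenyl]-1-oxotetrahydro-1H,3H-furo[3,4-c]furan-6a-carboxylate (racemic; cis-fused; both aryls cis to the lactone bridge, benzyl ester on the opposite face) | COc1cc([C@H]2O[C@@H](c3cc(OC)c(OC(=O)C(C)(C)C)c(OC)c3)[C@H]3COC(=O)[C@@]23C(=O)OCc2ccccc2)cc(OC)c1OC(=O)C(C)(C)C | intermediate
13 | 4,6-bis[3,5-dimethoxy-4-(pivaloyloxy)phenyl]-1-oxotetrahydro-1H,3H-furo[3,4-c]furan-6a-carboxylic acid (racemic; same configuration as 12; not isolated) | COc1cc([C@H]2O[C@@H](c3cc(OC)c(OC(=O)C(C)(C)C)c(OC)c3)[C@H]3COC(=O)[C@@]23C(=O)O)cc(OC)c1OC(=O)C(C)(C)C | intermediate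
14 | 4,6-bis[3,5-dimethoxy-4-(pivaloyloxy)phenyl]tetrahydro-1H,3H-furo[3,4-c]furan-1-one (racemic; cis-fused; both aryls cis to the lactone bridge, all four substituents of the tetrahydrofuran ring cis) | COc1cc([C@H]2O[C@@H](c3cc(OC)c(OC(=O)C(C)(C)C)c(OC)c3)[C@H]3COC(=O)[C@@H]23)cc(OC)c1OC(=O)C(C)(C)C | intermediate
15 | 4,4′-[(2R,3R,4S,5S)-3,4-bis(hydroxymethyl)tetrahydrofuran-2,5-diyl]bis(2,6-dimethoxyphenol) (meso, all-cis) | COc1cc([C@H]2O[C@@H](c3cc(OC)c(O)c(OC)c3)[C@@H](CO)[C@H]2CO)cc(OC)c1O | target

Total step count: 10 steps.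
Longest linear sequence: 8 steps (3 → 4 → 7 → 8 → 9 → 10 → 12 → 14 → 15; steps 2, 4, 5, 6, 7, 8, 9 and 10).

Steps most likely to fail

Step 7. The hindered, electronically tempered cyclopropane may open too slowly, or it may open through a free benzylic cation and so scramble the C4/C5 relation; loss of the silyl ether to the Lewis acid is a further possibility. The fallback builds the all-cis ring by one-face hydrogenation of a furan instead. It sets out from 2: Roskamp-type homologation with ethyl diazoacetate and NbCl5 (5 mol%) in CH2Cl2 should give ethyl 3-[3,5-dimethoxy-4-(pivaloyloxy)phenyl]-3-oxopropanoate F1. Oxidative enolate dimerisation (NaH, then I2, THF, 0 °C) should give diethyl 2,3-bis[3,5-dimethoxy-4-(pivaloyloxy)benzoyl]succinate F2 as a diastereomer mixture. Paal–Knorr cyclodehydration (TsOH·H2O, toluene, reflux) converges both diastereomers on diethyl 2,5-bis[3,5-dimethoxy-4-(pivaloyloxy)phenyl]furan-3,4-dicarboxylate F3. Hydrogenation over 5% Rh/Al2O3 (H2, 60 bar, EtOAc) should add all four hydrogens to one face and give diethyl all-cis-2,5-bis[3,5-dimethoxy-4-(pivaloyloxy)phenyl]tetrahydrofuran-3,4-dicarboxylate F4. LiAlH4 in THF then reduces both esters and removes both pivalates, and the sequence comes back to the route at 15.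

Step 9. Hydrogenolysis is kept short to spare the benzylic C–O bonds of the ring; the more likely failure is in the thermal stage, where CO2 loss may be sluggish or the strained all-cis ring may epimerise at C2 or C5 at 110 °C. The fallback removes the carboxyl group by a radical chain at room temperature (Barton decarboxylation). It sets out from 13, now isolated after the hydrogenolysis stage. Oxalyl chloride with catalytic DMF in CH2Cl2 should give 4,6-bis[3,5-dimethoxy-4-(pivaloyloxy)phenyl]-1-oxotetrahydro-1H,3H-furo[3,4-c]furan-6a-carbonyl chloride F5. The sodium salt of 2-mercaptopyridine N-oxide (C5H4NNaOS) with catalytic DMAP in THF, in the dark, converts it into the thiohydroxamate ester 2-thioxopyridin-1(2H)-yl 4,6-bis[3,5-dimethoxy-4-(pivaloyloxy)phenyl]-1-oxotetrahydro-1H,3H-furo[3,4-c]furan-6a-carboxylate F6. Irradiation with a tungsten lamp in the presence of t-BuSH should give the ring-fusion radical, which can take hydrogen only on the convex face, and the sequence comes back to the route at 14.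

Step 5. The alkoxide or alcohol formed in the reduction may close onto the cis benzyl ester before it can be silylated, which would destroy the diester that step 7 needs. The fallback puts the oxygenated carbon at the alcohol level before the three-membered ring exists. It sets out from 4: Luche reduction (NaBH4, CeCl3·7H2O, MeOH, 0 °C) should give 4-[(E)-3-hydroxyprop-1-en-1-yl]-2,6-dimethoxyphenyl pivalate F7, and TBSCl with imidazole should give 4-[(E)-3-{[(tert-butyldimethylsilyl)oxy]prop-1-en-1-yl}]-2,6-dimethoxyphenyl pivalate F8. In parallel, diazo transfer to 5 with 4-acetamidobenzenesulfonyl azide and Et3N in MeCN gives dibenzyl 2-diazomalonate F9. Carbenoid cyclopropanation of F8 with F9 under Rh2(esp)2 catalysis (esp = α,α,α′,α′-tetramethyl-1,3-benzenedipropanoate; CH2Cl2, slow addition) is stereospecific for the E alkene, and the sequence comes back to the route at 9.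

Further compounds
F1 | step 7 | ethyl 3-[3,5-dimethoxy-4-(pivaloyloxy)phenyl]-3-oxopropanoate | CCOC(=O)CC(=O)c1cc(OC)c(OC(=O)C(C)(C)C)c(OC)c1
F2 | step 7 | diethyl 2,3-bis[3,5-dimethoxy-4-(pivaloyloxy)benzoyl]succinate (diastereomer mixture) | CCOC(=O)C(C(=O)c1cc(OC)c(OC(=O)C(C)(C)C)c(OC)c1)C(C(=O)OCC)C(=O)c1cc(OC)c(OC(=O)C(C)(C)C)c(OC)c1
F3 | step 7 | diethyl 2,5-bis[3,5-dimethoxy-4-(pivaloyloxy)phenyl]furan-3,4-dicarboxylate | CCOC(=O)c1c(-c2cc(OC)c(OC(=O)C(C)(C)C)c(OC)c2)oc(-c2cc(OC)c(OC(=O)C(C)(C)C)c(OC)c2)c1C(=O)OCC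
F4 | step 7 | diethyl all-cis-2,5-bis[3,5-dimethoxy-4-(pivaloyloxy)phenyl]tetrahydrofuran-3,4-dicarboxylate (meso) | COc1cc([C@H]2O[C@@H](c3cc(OC)c(OC(=O)C(C)(C)C)c(OC)c3)[C@@H](C(=O)OCC)[C@H]2C(=O)OCC)cc(OC)c1OC(=O)C(C)(C)C
F5 | step 9 | 4,6-bis[3,5-dimethoxy-4-(pivaloyloxy)phenyl]-1-oxotetrahydro-1H,3H-furo[3,4-c]furan-6a-carbonyl chloride (racemic; configuration as 13) | COc1cc([C@H]2O[C@@H](c3cc(OC)c(OC(=O)C(C)(C)C)c(OC)c3)[C@H]3COC(=O)[C@@]23C(=O)Cl)cc(OC)c1OC(=O)C(C)(C)C
F6 | step 9 | 2-thioxopyridin-1(2H)-yl 4,6-bis[3,5-dimethoxy-4-(pivaloyloxy)phenyl]-1-oxotetrahydro-1H,3H-furo[3,4-c]furan-6a-carboxylate (racemic; configuration as 13) | COc1cc([C@H]2O[C@@H](c3cc(OC)c(OC(=O)C(C)(C)C)c(OC)c3)[C@H]3COC(=O)[C@@]23C(=O)ON2C=CC=CC2=S)cc(OC)c1OC(=O)C(C)(C)C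
F7 | step 5 | 4-[(E)-3-hydroxyprop-1-en-1-yl]-2,6-dimethoxyphenyl pivalate | COc1cc(/C=C/CO)cc(OC)c1OC(=O)C(C)(C)C
F8 | step 5 | 4-[(E)-3-{[(tert-butyldimethylsilyl)oxy]prop-1-en-1-yl}]-2,6-dimethoxyphenyl pivalate | COc1cc(/C=C/CO[Si](C)(C)C(C)(C)C)cc(OC)c1OC(=O)C(C)(C)C
F9 | step 5 | dibenzyl 2-diazomalonate | [N-]=[N+]=C(C(=O)OCc1ccccc1)C(=O)OCc1ccccc1
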